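**Strategy.** The target is read as a 3-unsubstituted, 7-endo nemorosone-type bicyclo[3.3.1]nonane-2,4,9-trione that has gained a prenyl group at C3 and two molecules of O2. Everything rests on C3, the carbon between the C2 and C4 ketones, which belongs both to the cycloheptane ring of the homoadamantane and to the 1,2-dioxepane. In one flask, a Claisen shift of an O-(1,1-dimethylallyl) enol ether forms the C3–CH2 bond, and Mn(III)/O2 then drives the C3 radical through 7-exo closure onto the endo C7 prenyl group, O2 capture, 7-exo peroxyl closure onto the new prenyl alkene (O–CH bond) and a second O2 capture. The precursor is a cage-free, peroxide-free enol ether with three stereocentres.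

Key step: step 11

Remarks on the chemistry (assumptions):
- Numbering used throughout: C1 = benzoyl-bearing bridgehead, C2–C3–C4 = diketone bridge, C5 = prenyl-bearing bridgehead, C6–C7–C8 = carbocyclic bridge (C8 gem-dimethyl), C9 = bridging ketone. "Endo" at C7 means syn to the C2–C4 bridge.
- The bicyclic β-diketones are drawn as one enol tautomer (C4–OH).
- The carbinol configuration in 7 is left undefined because step 6 destroys it.
- Enol ethers 12 and 13 are drawn as the O4 regioisomers; the O2 regioisomers give the same product in step 11.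
- Compounds 1 and 4 and all reagents are taken as commercial.

**Step 1**
Reactants: 1 2-bromo-3,3-diethoxyprop-1-ene
Product: 2 4,4-diethoxy-2-methyl-3-methylidenebutan-2-yl acetate
Conditions: n-BuLi, THF, −78 °C; acetone; then Ac2O, −78 → 0 °C
Reagents that add atoms: acetone CC(C)=O; acetic anhydride CC(=O)OC(C)=O
Why: Bromine–lithium exchange gives the α-lithioacrolein acetal, which undergoes 1,2-addition to acetone, and the tertiary lithium alkoxide is acetylated in situ (organolithium addition, O-acylation).

**Step 2**
Reactants: 2 4,4-diethoxy-2-methyl-3-methylidenebutan-2-yl acetate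
Product: 3 3-formyl-2-methylbut-3-en-2-yl acetate
Conditions: 1 M aq. oxalic acid, THF, 23 °C
Reagents that add atoms: water O
Why: Mild acid-catalysed acetal hydrolysis should free the α-methylene aldehyde while the tertiary allylic acetate survives the brief exposure.

**Step 3**
Reactants: 4 phenyl(2,4,6-trihydroxyphenyl)methanone
Product: 5 [2,4,6-trihydroxy-3-(3-methylbut-2-en-1-yl)phenyl](phenyl)methanone
Conditions: prenyl bromide (1.0 equiv), 10% aq. KOH, 0 °C
Reagents that add atoms: prenyl bromide CC(C)=CCBr
Why: C-alkylation of the acylphloroglucinol phenoxide in water (Friedel–Crafts-type C-prenylation) should give the mono-prenyl arene, which is separated from bis-prenylated material.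

**Step 4**
Reactants: 5 [2,4,6-trihydroxy-3-(3-methylbut-2-en-1-yl)phenyl](phenyl)methanone
Product: 6 [3-chloro-2,4,6-trihydroxy-5-(3-methylbut-2-en-1-yl)phenyl](phenyl)methanone
Conditions: NCS (1.0 equiv), MeCN, 0 °C
Reagents that add atoms: N-chlorosuccinimide O=C1CCC(=O)N1Cl
Why: Electrophilic aromatic chlorination should occur at the only free ring position, and the chlorine then blocks the future C3, otherwise the most nucleophilic ring carbon.

**Step 5**
Reactants: 6 [3-chloro-2,4,6-trihydroxy-5-(3-methylbut-2-en-1-yl)phenyl](phenyl)methanone; 3 3-formyl-2-methylbut-3-en-2-yl acetate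
Product: 7 chloro-adamantanol (1-benzoyl-3-chloro-10-hydroxy-8,8-dimethyl-5-prenyl-adamantane-2,4,9-trione)
Conditions: dimeric cinchona-derived quaternary ammonium phase-transfer catalyst (25 mol%, antipode chosen for the enantiomer shown), CsOH·H2O, 4 Å MS, CH2Cl2, −50 °C
Reagents that add atoms: none
Why: In this alkylative dearomatisation–annulation the prenyl-bearing carbon adds to the α-methylene aldehyde with loss of acetate (Michael addition–elimination), the benzoyl-bearing carbon closes onto the β,β-dimethyl enal (intramolecular Michael) and the chloro-enolate carbon traps the aldehyde by aldol addition, so the chiral ammonium ion pair sets C5 in the first C–C bond formation while C1, C7 and C3 follow from the adamantane geometry, because only an endo aldehyde can reach C3.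

**Step 6**
Reactants: 7 chloro-adamantanol
Product: 9 7-endo-(2-oxoethyl) 3-chloro enol, via methyl enol ether 8 (not isolated)
Conditions: MeOCH2PPh3Cl, KHMDS, THF, 0 → 23 °C; then 1 M HCl, THF, 0 → 23 °C
Reagents that add atoms: (methoxymethyl)triphenylphosphonium chloride COC[P+](c1ccccc1)(c1ccccc1)c1ccccc1.[Cl-]; water O
Why: Base opens the adamantanol by retro-aldol cleavage to the endo C7 aldehyde (C3 leaves as a stabilised chloro-enolate), Wittig methoxymethylenation captures it and enol ether hydrolysis gives the one-carbon-homologated aldehyde, with the endo configuration at C7 untouched.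

**Step 7**
Reactants: 9 7-endo-(2-oxoethyl) 3-chloro enol
Product: 10 3-chloro-7-endo-prenyl enol
Conditions: i-PrPPh3I, n-BuLi, THF, 0 °C; then 9, −78 → 23 °C
Reagents that add atoms: isopropyltriphenylphosphonium iodide CC(C)[P+](c1ccccc1)(c1ccccc1)c1ccccc1.[I-]
Why: Wittig olefination with the non-stabilised isopropylidene ylide (used in excess because the enol consumes one equivalent) should turn the aldehyde into the trisubstituted prenyl alkene while the hindered ketones stay untouched.

**Step 8**
Reactants: 10 3-chloro-7-endo-prenyl enol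
Product: 11 (1R,5S,7S)-1-benzoyl-4-hydroxy-8,8-dimethyl-5,7-diprenylbicyclo[3.3.1]non-3-ene-2,9-dione
Conditions: Zn dust, AcOH, 23 °C
Reagents that add atoms: none
Why: Reductive dehalogenation of the α-chloro-β-diketone through its zinc enolate should remove the blocking chlorine without touching the prenyl alkenes or the benzoyl group.

**Step 9**
Reactants: 11 3-unsubstituted enol
Product: 12 O-(2-methylbut-3-yn-2-yl) enol ether
Conditions: 3-chloro-3-methylbut-1-yne, DBU, CuCl2·2H2O (1 mol%), MeCN, 0 °C
Reagents that add atoms: 3-chloro-3-methylbut-1-yne CC(C)(Cl)C#C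
Why: Copper-catalysed propargylic substitution through a copper allenylidene should be attacked at the tertiary carbon by the acidic enol oxygen, as it is by phenols and vinylogous acids.

**Step 10**
Reactants: 12 O-(2-methylbut-3-yn-2-yl) enol ether
Product: 13 O-(2-methylbut-3-en-2-yl) enol ether
Conditions: H2 (1 atm), Lindlar catalyst, quinoline, EtOAc, 23 °C
Reagents that add atoms: none
Why: Lindlar semi-hydrogenation should reduce the terminal alkyne to the vinyl group and leave the trisubstituted prenyl alkenes alone.

**Step 11**
Reactants: 13 O-(2-methylbut-3-en-2-yl) enol ether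
Product: 15 target CNP0215795.1, via C3-prenyl enol 14 (not isolated)
Conditions: PhMe, 90 °C, Ar; then AcOH, Mn(OAc)3·2H2O (10 mol%), O2 (1 atm), 23 °C
Reagents that add atoms: dioxygen O=O
Why: Heating triggers a [3,3]-sigmatropic (Claisen) shift of the tert-allyl enol ether that forms the C3–CH2 bond and unmasks the enolisable β-diketone 14; Mn(III) then oxidises its enolate to the C3 radical, which adds 7-exo-trig to the endo C7 prenyl alkene (cycloheptane ring of the homoadamantane), the tertiary radical takes up O2, the peroxyl radical adds 7-exo-trig to the CH terminus of the new C3 prenyl group (1,2-dioxepane), and the second tertiary radical takes up O2 and is reduced by Mn(II)/AcOH to the hydroperoxide, which regenerates Mn(III). The closest known reaction types are the aliphatic Claisen rearrangement, the Mn(III)-mediated aerobic oxidative radical cyclisation of 1,3-dicarbonyl compounds with O2 capture, and peroxyl radical cyclisation onto alkenes. C3 is fixed by the cage, because the C7 side chain can only reach its endo face; the new cage CH is set by the alkene approaching with its CMe2 end turned away from the C8 gem-dimethyl group towards C4/C6; the O–CH centre is expected to form through a chair-like seven-membered transition state with the CMe2 radical terminus pseudo-equatorial, which puts its hydrogen cis to the hydrogen of the cage CH, as in the target. The step needs the C3 radical to cyclise faster than it captures O2, which the delocalised β-diketone radical and the prenyl group held directly over C3 should secure, and it needs the first peroxyl radical to cyclise before it is reduced, which the low Mn loading and the fully substituted C3 in the tether favour.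

**Compound list**

1 | 2-bromo-3,3-diethoxyprop-1-ene (2-bromoacrolein diethyl acetal) | C=C(Br)C(OCC)OCC | starting material
2 | 4,4-diethoxy-2-methyl-3-methylidenebutan-2-yl acetate | C=C(C(OCC)OCC)C(C)(C)OC(C)=O | intermediate
3 | 3-formyl-2-methylbut-3-en-2-yl acetate (3-acetoxy-3-methyl-2-methylidenebutanal) | C=C(C=O)C(C)(C)OC(C)=O | intermediate
4 | phenyl(2,4,6-trihydroxyphenyl)methanone | O=C(c1ccccc1)c1c(O)cc(O)cc1O | starting material
5 | [2,4,6-trihydroxy-3-(3-methylbut-2-en-1-yl)phenyl](phenyl)methanone | CC(C)=CCc1c(O)cc(O)c(C(=O)c2ccccc2)c1O | intermediate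
6 | [3-chloro-2,4,6-trihydroxy-5-(3-methylbut-2-en-1-yl)phenyl](phenyl)methanone | CC(C)=CCc1c(O)c(Cl)c(O)c(C(=O)c2ccccc2)c1O | intermediate
7 | chloro-adamantanol: 1-benzoyl-3-chloro-10-hydroxy-8,8-dimethyl-5-(3-methylbut-2-en-1-yl)adamantane-2,4,9-trione (C10 = carbinol carbon bridging C3 and C7; carbinol configuration undefined; C1, C5, C7 as in 11) | CC(C)=CC[C@]12C[C@@H]3C(O)[C@](Cl)(C1=O)C(=O)[C@](C(=O)c4ccccc4)(C2=O)C3(C)C | intermediate
8 | 1-benzoyl-3-chloro-4-hydroxy-7-endo-(2-methoxyethenyl)-8,8-dimethyl-5-prenylbicyclo[3.3.1]non-3-ene-2,9-dione (E/Z mixture; C1, C5, C7 arranged as in 11) | COC=C[C@H]1C[C@@]2(CC=C(C)C)C(O)=C(Cl)C(=O)[C@](C(=O)c3ccccc3)(C2=O)C1(C)C | intermediate (not isolated)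
9 | 1-benzoyl-3-chloro-4-hydroxy-8,8-dimethyl-7-endo-(2-oxoethyl)-5-prenylbicyclo[3.3.1]non-3-ene-2,9-dione (C1, C5, C7 arranged as in 11) | O=CC[C@H]1C[C@@]2(CC=C(C)C)C(O)=C(Cl)C(=O)[C@](C(=O)c3ccccc3)(C2=O)C1(C)C | intermediate
10 | 1-benzoyl-3-chloro-4-hydroxy-8,8-dimethyl-5,7-bis(3-methylbut-2-en-1-yl)bicyclo[3.3.1]non-3-ene-2,9-dione (7-endo; C1, C5, C7 arranged as in 11) | CC(C)=CC[C@H]1C[C@@]2(CC=C(C)C)C(O)=C(Cl)C(=O)[C@](C(=O)c3ccccc3)(C2=O)C1(C)C | intermediate
11 | (1R,5S,7S)-1-benzoyl-4-hydroxy-8,8-dimethyl-5,7-bis(3-methylbut-2-en-1-yl)bicyclo[3.3.1]non-3-ene-2,9-dione (C7 prenyl endo) | CC(C)=CC[C@H]1C[C@@]2(CC=C(C)C)C(O)=CC(=O)[C@](C(=O)c3ccccc3)(C2=O)C1(C)C | intermediate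
12 | 1-benzoyl-8,8-dimethyl-4-[(2-methylbut-3-yn-2-yl)oxy]-5,7-bis(3-methylbut-2-en-1-yl)bicyclo[3.3.1]non-3-ene-2,9-dione (C1, C5, C7 as in 11) | CC(C)=CC[C@H]1C[C@@]2(CC=C(C)C)C(OC(C)(C)C#C)=CC(=O)[C@](C(=O)c3ccccc3)(C2=O)C1(C)C | intermediate
13 | 1-benzoyl-8,8-dimethyl-4-[(2-methylbut-3-en-2-yl)oxy]-5,7-bis(3-methylbut-2-en-1-yl)bicyclo[3.3.1]non-3-ene-2,9-dione (C1, C5, C7 as in 11) | CC(C)=CC[C@H]1C[C@@]2(CC=C(C)C)C(OC(C)(C)C=C)=CC(=O)[C@](C(=O)c3ccccc3)(C2=O)C1(C)C | intermediate
14 | 1-benzoyl-4-hydroxy-8,8-dimethyl-3,5,7-tris(3-methylbut-2-en-1-yl)bicyclo[3.3.1]non-3-ene-2,9-dione (C7 prenyl endo; C1, C5, C7 as in 11) | CC(C)=CC[C@H]1C[C@@]2(CC=C(C)C)C(O)=C(CC=C(C)C)C(=O)[C@](C(=O)c3ccccc3)(C2=O)C1(C)C | intermediate (not isolated)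
15 | target CNP0215795.1: homoadamantane-2,4,9-trione (C1 benzoyl, C5 prenyl, C8 gem-dimethyl) in which C3 and the adjacent cage CH are joined through –CH2–CH[C(CH3)2OOH]–O–O–C(CH3)2– into a 1,2-dioxepane | CC(C)=CC[C@]12C[C@@H]3C[C@@H]4C(C)(C)OO[C@H](C(C)(C)OO)C[C@@]4(C1=O)C(=O)[C@](C(=O)c1ccccc1)(C2=O)C3(C)C | target

**Count and risks**

Total step count: 11. Longest linear sequence: 9 steps (steps 3–11, from 4); steps 1–2 make the three-carbon partner 3.

The three steps most likely to fail:

1. Step 11 (key step). The C3 radical may capture O2 before the 7-exo closure, the first peroxyl radical may be reduced before it reaches the C3 prenyl alkene, or the facial selectivity at the O–CH carbon may be poor. The fallback sets out from 13 and separates the events. The Claisen shift is run alone (PhMe, 90 °C) and enol 14 is isolated. Enol 14 is then oxidised with Mn(OAc)3 (2 equiv) and added Mn(OAc)2 under O2 in AcOH at 10 °C, conditions meant to reduce the first peroxyl radical as soon as it forms. This should give the cage hydroperoxide with the C3 prenyl group intact F1. F1 is then closed in a separate peroxyl-radical chain reaction (di-tert-butyl hyponitrite, O2, benzene, 30 °C), in which the final peroxyl radical takes its hydrogen from F1. This comes back to the route at 15.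

2. Step 5. The ring closure may start from the chlorine-bearing carbon instead of the benzoyl-bearing carbon, the aldol trap may not hold the aldehyde endo, or the ion-pair control of C5 may be weak with the chlorinated arene. The fallback sets out from 6 and 3. The C-alkylation alone is run under the same chiral phase-transfer conditions at −70 °C and stopped at the monocyclic dearomatised enal F2. F2 is then cyclised under acid (conc. HCl, THF, 0 °C). There the enol carbon that carries the benzoyl group attacks the protonated β,β-dimethyl enal, and the aldehyde is trapped by aldol addition. This comes back at 7.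

3. Step 9. The enolate may react at C3 instead of at oxygen, or the propargyl ether may rearrange before it is reduced. The fallback sets out from 11. Oxalyl chloride with catalytic DMF (CH2Cl2, 0 °C) gives the vinylogous acid chloride F3. Addition–elimination with potassium 2-methylbut-3-en-2-olate (THF, −20 °C) then gives 13 directly, which bypasses 12 and step 10.

**Further compounds**

F1 | step 11 | homoadamantane-2,4,9-trione with C3 prenyl group intact and a 2-hydroperoxypropan-2-yl group on the cage CH next to C3 (C1 benzoyl, C5 prenyl, C8 gem-dimethyl) | CC(C)=CC[C@]12C[C@@H]3C[C@H](C(C)(C)OO)[C@](CC=C(C)C)(C1=O)C(=O)[C@](C(=O)c1ccccc1)(C2=O)C3(C)C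
F2 | step 5 | 2-benzoyl-4-chloro-3,5-dihydroxy-6-(2-formyl-3-methylbut-2-en-1-yl)-6-(3-methylbut-2-en-1-yl)cyclohexa-2,4-dien-1-one (one enol tautomer; quaternary carbon as the future C5) | CC(C)=CC[C@]1(CC(C=O)=C(C)C)C(=O)C(Cl)=C(O)C(C(=O)c2ccccc2)=C1O
F3 | step 9 | 1-benzoyl-4-chloro-8,8-dimethyl-5,7-bis(3-methylbut-2-en-1-yl)bicyclo[3.3.1]non-3-ene-2,9-dione (C1, C5, C7 as in 11) | CC(C)=CC[C@H]1C[C@@]2(CC=C(C)C)C(Cl)=CC(=O)[C@](C(=O)c3ccccc3)(C2=O)C1(C)C
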